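**Retrosynthetic overview**

1. Target ⇐ bicyclic 3-hydroxy-3-ene-2,8-dione (diosphenol) by C-8 reduction and epimerisation, O-methylation, 1,4-reduction and acetylation.
2. Key disconnection of that bicycle: C-8–C-5 closes the six-membered ring (C-1, C-2, C-3, C-4, C-5, C-8) first, by 4π opening and 6π closure of a cyclobutenone; C-7–C-1 then closes the bridging five-membered ring by benzylic cation capture. Both happen in one flask from a 4-alkenyl-4-hydroxycyclobutenone.
3. Enabling feature: C-3, C-2, C-1 and C-8 are four contiguous oxygen-bearing carbons of the six-membered ring and map onto the four carbons of dimethyl squarate, whose future C-8–C-3 σ bond is cleaved. Quaternary C-5 stops the ring-expanded product from aromatising, and C-7 is a 3,4-dimethoxybenzylic carbon that ionises easily.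
4. Cyclobutenone ⇐ dimethyl squarate + alkenyllithium; alkenyl iodide ⇐ anti homopropargylic alcohol by syn allylalumination and iodination; alcohol ⇐ 3,4-dimethoxybenzaldehyde + (R)-but-3-yn-2-yl mesylate, which sets C-6.
5. Numbering used throughout (bicyclo[3.2.1]octane): C-1 MeO-bearing bridgehead, C-2 ketone, C-3 CH–OMe, C-4 CH2, C-5 allyl-bearing bridgehead, C-6 CH–Me, C-7 CH–aryl, C-8 CH–OAc.

Key step: step 5

Assumption: (R)-but-3-yn-2-ol, 3,4-dimethoxybenzaldehyde and dimethyl squarate are taken as commercial; the carbinol configuration next to the aryl group is irrelevant because that centre is ionised in step 5.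

**Step 1**
Reactants: 1 (R)-but-3-yn-2-ol
Product: 2 (R)-but-3-yn-2-yl methanesulfonate
Conditions: MsCl, Et3N, CH2Cl2, −78 → 0 °C
Reagents that add atoms: methanesulfonyl chloride CS(=O)(=O)Cl
Why: Sulfonate ester formation at oxygen leaves the C–O bond and hence the R configuration untouched.

**Step 2**
Reactants: 2 (R)-but-3-yn-2-yl methanesulfonate; 3 3,4-dimethoxybenzaldehyde
Product: 5 (1S,2S)-1-(3,4-dimethoxyphenyl)-2-methylbut-3-yn-1-ol, via allenylzinc 4 (not isolated)
Conditions: Pd(OAc)2 (5 mol %), PPh3 (5 mol %), Et2Zn (3 equiv), THF, −78 → −20 °C; aq. NH4Cl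
Reagents that add atoms: none
Why: Marshall propargylation, in which zerovalent palladium displaces the mesylate anti (SN2'), Et2Zn transmetalates to allenylzinc 4, and cyclic SE2' addition to the aldehyde transfers the chirality of 2 to the methyl-bearing carbon (the later C-6, net inversion) and sets the carbinol anti to it.

**Step 3**
Reactants: 5 (1S,2S)-1-(3,4-dimethoxyphenyl)-2-methylbut-3-yn-1-ol
Product: 7 (1S,2S,3E)-1-(3,4-dimethoxyphenyl)-4-iodo-2-methyl-3-(prop-2-en-1-yl)but-3-en-1-ol, via alkenylalane 6 (not isolated)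
Conditions: i-Bu2AlCH2CH=CH2 (3 equiv), Cp2ZrCl2 (0.3 equiv), (CH2Cl)2, 0 °C → rt; then I2, THF, −30 → 0 °C; aq. HCl, aq. Na2S2O3
Reagents that add atoms: allyl(diisobutyl)alane C=CC[Al](CC(C)C)CC(C)C; iodine II
Why: Zirconium-catalysed carboalumination of the terminal alkyne (Negishi allylalumination) adds allyl and aluminium syn with allyl on the internal carbon, and iodinolysis of the C–Al bond with retention fixes the E alkene with iodine cis to allyl, the carbinol being carried as its aluminium alkoxide.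

**Step 4**
Reactants: 7 (1S,2S,3E)-1-(3,4-dimethoxyphenyl)-4-iodo-2-methyl-3-(prop-2-en-1-yl)but-3-en-1-ol; 8 3,4-dimethoxycyclobut-3-ene-1,2-dione
Product: 10 4-[(1E,3S,4S)-4-(3,4-dimethoxyphenyl)-4-hydroxy-3-methyl-2-(prop-2-en-1-yl)but-1-en-1-yl]-4-hydroxy-2,3-dimethoxycyclobut-2-en-1-one (both C-4 epimers), via dilithio species 9 (not isolated)
Conditions: MeLi (1.0 equiv), THF, −78 °C; t-BuLi (2.1 equiv), −78 °C; then 8, −78 °C; aq. NH4Cl, −78 °C
Reagents that add atoms: none
Why: Iodine–lithium exchange with retention of alkene geometry and 1,2-addition of the alkenyllithium to one squarate carbonyl is the standard entry to 4-hydroxycyclobutenones for the Moore rearrangement; the new carbinol carbon forms as both epimers, which is harmless because it becomes sp2 in step 5.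

**Step 5**
Reactants: 10 4-[(1E,3S,4S)-4-(3,4-dimethoxyphenyl)-4-hydroxy-3-methyl-2-(prop-2-en-1-yl)but-1-en-1-yl]-4-hydroxy-2,3-dimethoxycyclobut-2-en-1-one
Product: 13 (1S,5R,6R,7S)-7-(3,4-dimethoxyphenyl)-3-hydroxy-1-methoxy-6-methyl-5-(prop-2-en-1-yl)bicyclo[3.2.1]oct-3-ene-2,8-dione, via dienylketene 11 (not isolated), via enedione 12 (not isolated)
Conditions: PhCl, 110 °C; then 0 °C, CF3CO2H (10 equiv), 0 °C → rt; aq. NaHCO3
Reagents that add atoms: none
Why: Heating opens the cyclobutenone by conrotatory 4π electrocyclic ring opening (OH rotating outwards, alkenyl inwards) to dienylketene 11, which closes the six-membered ring (C-1, C-2, C-3, C-4, C-5, C-8) by disrotatory 6π electrocyclisation and so forms the C-8–C-5 bond; because C-5 is quaternary the hydroxydienone cannot aromatise and ketonises to enedione 12, which is the Moore rearrangement. Trifluoroacetic acid then ionises the 3,4-dimethoxybenzylic alcohol and the C-3 enol of 12 captures the cation at C-1 in a 5-exo-trig cation–olefin closure of the five-membered ring (C-1, C-7, C-6, C-5, C-8), forming the C-7–C-1 bond, after which the water set free hydrolyses the C-2 methoxy oxocarbenium with loss of methanol to give the diosphenol. The closest known reaction types are the Moore ring expansion of 4-alkenyl-4-hydroxycyclobutenones and the acid-mediated C-alkylation of alkoxy dienones by benzylic cations that operates in quinone monoketal–propenylarene [5+2] cycloadditions and in the acid isomerisation of hydrobenzofuran neolignans to bicyclo[3.2.1]octanes. C-5 is set in the 6π step by the C-6 stereocentre: with the branched chain on the outward position of the E alkene, allylic 1,2-strain puts C-6–H beside the geminal allyl group, the methyl group inside and the carbinol branch anti, so that the ketene carbon should bond on the methyl-flanked face. C-1 is then fixed by the tether (the cation reaches C-1 only across the face that carries the side chain) and C-7 by the cation conformer in which C-6–H eclipses the aryl group, which places aryl trans to methyl (aryl endo, methyl exo). The step needs this facial selectivity, ketonisation faster than [3,3] shift of the allyl group, and C- over O-alkylation; the first rests on the alkene geometry made in step 3, the second on the free 4-OH, and O-alkylation at the C-8 or C-3 oxygen is reversible in acid so that the C–C product is the sink.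

**Step 6**
Reactants: 13 (1S,5R,6R,7S)-7-(3,4-dimethoxyphenyl)-3-hydroxy-1-methoxy-6-methyl-5-(prop-2-en-1-yl)bicyclo[3.2.1]oct-3-ene-2,8-dione
Product: 14 (1S,5R,6R,7S,8R)-7-(3,4-dimethoxyphenyl)-3,8-dihydroxy-1-methoxy-6-methyl-5-(prop-2-en-1-yl)bicyclo[3.2.1]oct-3-en-2-one
Conditions: NaBH4, NaOH (1 equiv), EtOH/H2O, −20 → 0 °C; aq. HCl to pH 4
Reagents that add atoms: none
Why: Borohydride reduction of a ketone, in which the diosphenol is present as its enolate and so masks the C-2/C-3 dicarbonyl unit, leaving only the strained bridging C-8 ketone to react; hydride should arrive from the face of the unsaturated C-2–C-4 bridge because the exo methyl at C-6 blocks the other face, which gives the 8R alcohol (OH towards C-6/C-7) that step 8 corrects.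

**Step 7**
Reactants: 14 (1S,5R,6R,7S,8R)-7-(3,4-dimethoxyphenyl)-3,8-dihydroxy-1-methoxy-6-methyl-5-(prop-2-en-1-yl)bicyclo[3.2.1]oct-3-en-2-one
Product: 15 (1S,5R,6R,7S,8R)-7-(3,4-dimethoxyphenyl)-8-hydroxy-1,3-dimethoxy-6-methyl-5-(prop-2-en-1-yl)bicyclo[3.2.1]oct-3-en-2-one
Conditions: TMSCHN2, MeOH/PhMe 1:4, 0 °C → rt
Reagents that add atoms: (trimethylsilyl)diazomethane C[Si](C)(C)C=[N+]=[N-]
Why: O-Methylation of an acidic enol by a diazoalkane, in which only the diosphenol OH is acidic enough to protonate the reagent, so the hindered C-8 alcohol and all stereocentres stay untouched.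

**Step 8**
Reactants: 15 (1S,5R,6R,7S,8R)-7-(3,4-dimethoxyphenyl)-8-hydroxy-1,3-dimethoxy-6-methyl-5-(prop-2-en-1-yl)bicyclo[3.2.1]oct-3-en-2-one
Product: 17 (1S,5R,6R,7S,8S)-7-(3,4-dimethoxyphenyl)-8-hydroxy-1,3-dimethoxy-6-methyl-5-(prop-2-en-1-yl)bicyclo[3.2.1]oct-3-en-2-one, via aldehyde enolate 16 (not isolated)
Conditions: KOt-Bu (0.2 equiv), THF/t-BuOH, 0 °C → rt; AcOH
Reagents that add atoms: none
Why: Base-mediated retro-aldol/aldol equilibration of a β-hydroxy ketone, in which the C-8 alkoxide opens the C-1–C-8 bond to aldehyde enolate 16 and transannular aldol closure returns the bicycle with C-1 in the only configuration the ring allows and C-8 under thermodynamic control, the 8S alcohol (OH over the C-2–C-4 bridge, away from the exo C-6 methyl) being the less crowded epimer.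

**Step 9**
Reactants: 17 (1S,5R,6R,7S,8S)-7-(3,4-dimethoxyphenyl)-8-hydroxy-1,3-dimethoxy-6-methyl-5-(prop-2-en-1-yl)bicyclo[3.2.1]oct-3-en-2-one
Product: 19 (1S,3S,5S,6R,7S,8S)-7-(3,4-dimethoxyphenyl)-8-hydroxy-1,3-dimethoxy-6-methyl-5-(prop-2-en-1-yl)bicyclo[3.2.1]octan-2-one, via copper enolate 18 (not isolated)
Conditions: [(Ph3P)CuH]6 (0.5 equiv), PhMe, H2O (5 equiv), rt; aq. NH4Cl
Reagents that add atoms: none
Why: Stryker conjugate reduction, in which the monovalent copper hydride adds hydride 1,4 to the enone and leaves the isolated terminal alkene alone, and copper enolate 18 should be protonated at C-3 on the face that carries the neighbouring 8-OH (internal proton relay from water), which places 3-OMe anti to C-8 as in the target.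

**Step 10**
Reactants: 19 (1S,3S,5S,6R,7S,8S)-7-(3,4-dimethoxyphenyl)-8-hydroxy-1,3-dimethoxy-6-methyl-5-(prop-2-en-1-yl)bicyclo[3.2.1]octan-2-one
Product: 20 (1S,3S,5S,6R,7S,8S)-7-(3,4-dimethoxyphenyl)-1,3-dimethoxy-6-methyl-2-oxo-5-(prop-2-en-1-yl)bicyclo[3.2.1]octan-8-yl acetate
Conditions: Ac2O, DMAP (0.2 equiv), pyridine, rt → 40 °C
Reagents that add atoms: acetic anhydride CC(=O)OC(C)=O
Why: DMAP-catalysed acylation of the hindered secondary alcohol under weakly basic conditions that touch no stereocentre.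

**Compound list**

1 | (R)-but-3-yn-2-ol | C#C[C@@H](C)O | starting material
2 | (R)-but-3-yn-2-yl methanesulfonate | C#C[C@@H](C)OS(C)(=O)=O | intermediate
3 | 3,4-dimethoxybenzaldehyde | COc1ccc(C=O)cc1OC | starting material
4 | (aS)-buta-1,2-dien-1-yl(ethyl)zinc | CC[Zn][CH]=[C@@]=[CH]C | intermediate
5 | (1S,2S)-1-(3,4-dimethoxyphenyl)-2-methylbut-3-yn-1-ol | C#C[C@H](C)[C@H](O)c1ccc(OC)c(OC)c1 | intermediate
6 | diisobutyl{(1E,3S,4S)-4-(3,4-dimethoxyphenyl)-4-[(diisobutylalumanyl)oxy]-3-methyl-2-(prop-2-en-1-yl)but-1-en-1-yl}alumane | CC(C)C[Al](CC(C)C)/C=C(\CC=C)[C@H](C)[C@H](O[Al](CC(C)C)CC(C)C)c1ccc(OC)c(OC)c1 | intermediate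
7 | (1S,2S,3E)-1-(3,4-dimethoxyphenyl)-4-iodo-2-methyl-3-(prop-2-en-1-yl)but-3-en-1-ol | I/C=C(\CC=C)[C@H](C)[C@H](O)c1ccc(OC)c(OC)c1 | intermediate
8 | 3,4-dimethoxycyclobut-3-ene-1,2-dione (dimethyl squarate) | COC1=C(OC)C(=O)C1=O | starting material
9 | lithium (1S,2S,3E)-1-(3,4-dimethoxyphenyl)-4-lithio-2-methyl-3-(prop-2-en-1-yl)but-3-en-1-olate | [Li]/C=C(\CC=C)[C@H](C)[C@H](O[Li])c1ccc(OC)c(OC)c1 | intermediate
10 | 4-[(1E,3S,4S)-4-(3,4-dimethoxyphenyl)-4-hydroxy-3-methyl-2-(prop-2-en-1-yl)but-1-en-1-yl]-4-hydroxy-2,3-dimethoxycyclobut-2-en-1-one (both C-4 epimers) | COC1=C(OC)C(O)(/C=C(\CC=C)[C@H](C)[C@H](O)c2ccc(OC)c(OC)c2)C1=O | intermediate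
11 | (3Z,5E,7S,8S)-8-(3,4-dimethoxyphenyl)-4,8-dihydroxy-2,3-dimethoxy-7-methyl-6-(prop-2-en-1-yl)octa-1,3,5-trien-1-one | O=C=C(OC)/C(OC)=C(O)\C=C(/CC=C)[C@H](C)[C@H](O)c1ccc(OC)c(OC)c1 | intermediate
12 | (5S)-5-[(1S,2S)-1-(3,4-dimethoxyphenyl)-1-hydroxypropan-2-yl]-2,3-dimethoxy-5-(prop-2-en-1-yl)cyclohex-2-ene-1,4-dione | O=C1C(OC)=C(OC)C(=O)C[C@@]1(CC=C)[C@H](C)[C@H](O)c2ccc(OC)c(OC)c2 | intermediate
13 | (1S,5R,6R,7S)-7-(3,4-dimethoxyphenyl)-3-hydroxy-1-methoxy-6-methyl-5-(prop-2-en-1-yl)bicyclo[3.2.1]oct-3-ene-2,8-dione | C=CC[C@]12C=C(O)C(=O)[C@](OC)([C@H](c3ccc(OC)c(OC)c3)[C@H]1C)C2=O | intermediate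
14 | (1S,5R,6R,7S,8R)-7-(3,4-dimethoxyphenyl)-3,8-dihydroxy-1-methoxy-6-methyl-5-(prop-2-en-1-yl)bicyclo[3.2.1]oct-3-en-2-one | C=CC[C@]12C=C(O)C(=O)[C@](OC)([C@H](c3ccc(OC)c(OC)c3)[C@H]1C)[C@@H]2O | intermediate
15 | (1S,5R,6R,7S,8R)-7-(3,4-dimethoxyphenyl)-8-hydroxy-1,3-dimethoxy-6-methyl-5-(prop-2-en-1-yl)bicyclo[3.2.1]oct-3-en-2-one | C=CC[C@]12C=C(OC)C(=O)[C@](OC)([C@H](c3ccc(OC)c(OC)c3)[C@H]1C)[C@@H]2O | intermediate
16 | potassium (3S,4R,5R)-3-(3,4-dimethoxyphenyl)-5-formyl-2,7-dimethoxy-4-methyl-5-(prop-2-en-1-yl)cyclohepta-1,6-dien-1-olate | C=CC[C@]1(C=O)C=C(OC)C([O-])=C(OC)[C@H](c2ccc(OC)c(OC)c2)[C@H]1C.[K+] | intermediate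
17 | (1S,5R,6R,7S,8S)-7-(3,4-dimethoxyphenyl)-8-hydroxy-1,3-dimethoxy-6-methyl-5-(prop-2-en-1-yl)bicyclo[3.2.1]oct-3-en-2-one | C=CC[C@]12C=C(OC)C(=O)[C@](OC)([C@H](c3ccc(OC)c(OC)c3)[C@H]1C)[C@H]2O | intermediate
18 | monovalent copper enolate of 19, {[(1S,5S,6R,7S,8S)-7-(3,4-dimethoxyphenyl)-8-hydroxy-1,3-dimethoxy-6-methyl-5-(prop-2-en-1-yl)bicyclo[3.2.1]oct-2-en-2-yl]oxy}copper (phosphine ligand omitted) | C=CC[C@]12CC(OC)=C(O[Cu])[C@](OC)([C@H](c3ccc(OC)c(OC)c3)[C@H]1C)[C@H]2O | intermediate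
19 | (1S,3S,5S,6R,7S,8S)-7-(3,4-dimethoxyphenyl)-8-hydroxy-1,3-dimethoxy-6-methyl-5-(prop-2-en-1-yl)bicyclo[3.2.1]octan-2-one | C=CC[C@]12C[C@H](OC)C(=O)[C@](OC)([C@H](c3ccc(OC)c(OC)c3)[C@H]1C)[C@H]2O | intermediate
20 | (1S,3S,5S,6R,7S,8S)-7-(3,4-dimethoxyphenyl)-1,3-dimethoxy-6-methyl-2-oxo-5-(prop-2-en-1-yl)bicyclo[3.2.1]octan-8-yl acetate | C=CC[C@]12C[C@H](OC)C(=O)[C@](OC)([C@H](c3ccc(OC)c(OC)c3)[C@H]1C)[C@H]2OC(C)=O | target

**Totals and risks**

Total step count: 10. Longest linear sequence: 10 steps (1 → 20).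

Steps most likely to fail:

1. Step 5 (key step). What may go wrong: poor facial selectivity of the 6π closure with respect to the C-6 stereocentre, so that C-5 forms as both epimers; or [3,3] shift of the allyl group in the transient dienone before it ketonises. Fallback by the acid-promoted [5+2] cycloaddition of a quinone monoketal with a propenylarene, which makes the C-6–C-5 and C-7–C-1 bonds instead. It sets out from 3: Wittig ethylidenation (Ph3P=CHCH3, then I2-catalysed E/Z equilibration) would give (E)-1,2-dimethoxy-4-(prop-1-en-1-yl)benzene F1. Commercial 2,3,4-trimethoxyphenol would be O-allylated (allyl bromide, K2CO3) to 1,2,3-trimethoxy-4-(prop-2-en-1-yloxy)benzene F2. Claisen rearrangement (PhNEt2, 190 °C) would give 2,3,4-trimethoxy-6-(prop-2-en-1-yl)phenol F3, and PhI(OAc)2 in MeOH the quinone monoketal 4,4,5,6-tetramethoxy-2-(prop-2-en-1-yl)cyclohexa-2,5-dien-1-one F4. TMSOTf in MeCN at −30 °C would ionise F4, and the cation should add to F1 across its allyl-bearing and methoxy-bearing termini to give racemic (1S*,5R*,6R*,7S*)-7-(3,4-dimethoxyphenyl)-1,3-dimethoxy-6-methyl-5-(prop-2-en-1-yl)bicyclo[3.2.1]oct-3-ene-2,8-dione F5 (aryl endo, methyl exo from the E alkene). NaBH4 would reduce the bridging ketone to racemic (1S*,5R*,6R*,7S*,8R*)-7-(3,4-dimethoxyphenyl)-8-hydroxy-1,3-dimethoxy-6-methyl-5-(prop-2-en-1-yl)bicyclo[3.2.1]oct-3-en-2-one F6, and preparative HPLC on a chiral stationary phase would give 15, where the route is rejoined before step 8.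

2. Step 8. What may go wrong: the retro-aldol opening does not reverse cleanly (the ring-opened keto aldehyde is drained by other pathways), or equilibration at C-8 stays incomplete. Fallback that keeps the C-1–C-8 bond intact, from 15: Oppenauer/Meerwein–Ponndorf–Verley equilibration with Al(Oi-Pr)3 and a sub-stoichiometric hydride acceptor (cyclohexanone) in toluene at 80 °C. Reversible hydride transfer through the 8-ketone (1S,5R,6R,7S)-7-(3,4-dimethoxyphenyl)-1,3-dimethoxy-6-methyl-5-(prop-2-en-1-yl)bicyclo[3.2.1]oct-3-ene-2,8-dione F7 should equilibrate the carbinol centre and lead to 17.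

3. Step 9. What may go wrong: low reactivity of the hindered, electron-rich α-methoxy enone towards the copper hydride, or protonation at C-3 from the wrong face.

**Further compounds**

F1 | step 5 | (E)-1,2-dimethoxy-4-(prop-1-en-1-yl)benzene | C/C=C/c1ccc(OC)c(OC)c1
F2 | step 5 | 1,2,3-trimethoxy-4-(prop-2-en-1-yloxy)benzene | C=CCOc1ccc(OC)c(OC)c1OC
F3 | step 5 | 2,3,4-trimethoxy-6-(prop-2-en-1-yl)phenol | C=CCc1cc(OC)c(OC)c(OC)c1O
F4 | step 5 | 4,4,5,6-tetramethoxy-2-(prop-2-en-1-yl)cyclohexa-2,5-dien-1-one | C=CCC1=CC(OC)(OC)C(OC)=C(OC)C1=O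
F5 | step 5 | racemic (1S*,5R*,6R*,7S*)-7-(3,4-dimethoxyphenyl)-1,3-dimethoxy-6-methyl-5-(prop-2-en-1-yl)bicyclo[3.2.1]oct-3-ene-2,8-dione (one enantiomer drawn) | C=CC[C@]12C=C(OC)C(=O)[C@](OC)([C@H](c3ccc(OC)c(OC)c3)[C@H]1C)C2=O
F6 | step 5 | racemic (1S*,5R*,6R*,7S*,8R*)-7-(3,4-dimethoxyphenyl)-8-hydroxy-1,3-dimethoxy-6-methyl-5-(prop-2-en-1-yl)bicyclo[3.2.1]oct-3-en-2-one (one enantiomer drawn) | C=CC[C@]12C=C(OC)C(=O)[C@](OC)([C@H](c3ccc(OC)c(OC)c3)[C@H]1C)[C@@H]2O
F7 | step 8 | (1S,5R,6R,7S)-7-(3,4-dimethoxyphenyl)-1,3-dimethoxy-6-methyl-5-(prop-2-en-1-yl)bicyclo[3.2.1]oct-3-ene-2,8-dione (single enantiomer) | C=CC[C@]12C=C(OC)C(=O)[C@](OC)([C@H](c3ccc(OC)c(OC)c3)[C@H]1C)C2=O
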